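**Plan**

1. Numbering: heavy atoms are counted along the target SMILES (C1–C26, oxygens included). Ring A is C6/C7/C9/C10/C11/C13 and ring B is C6/C13/C14/C15/C17/C18.
2. Enabling feature: arene carbon C19 is bonded to C18, and C18 lies β to C15 in ring B. The bond C18–C19 (five-membered ring C6/C13/C26/C19/C18) is therefore cut as a conjugate Friedel–Crafts closure of a C13 aryl group onto a C15 enone.
3. Further cuts, in retrosynthetic order: the two aryl O–H (as methyl ethers), C15–CH3 (enol triflate coupling), C2=CH2 (methylenation of a C4 acetyl group), C4–C9 (Michael addition onto the ring A enedione), C13–C26 (enolate arylation), C13–C14 with C6–C18 (Diels–Alder), and C5–C6 (radical alkylation of benzoquinone).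
4. Forward: ring A is the quinone. Ring B is fused on by a Diels–Alder reaction while C9=C10 is masked as a cyclopentadiene adduct. After unmasking, C13 is arylated and the cyclopentane is closed (C4–C9). Only then is the indane ring closed, because with the enedione consumed C18 is the only acceptor carbon the aryl group can reach (C10 would otherwise compete).
5. Stereochemistry: C6 comes from a catalytic enantioselective cyclopentadiene Diels–Alder reaction whose adduct steers the second diene. C13 is set by arylation anti to the C6 side chain. C9 and C18 follow from the ring constraints of their closures. C4 is set by base equilibration of the acetyl-bearing carbon to the exo position.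
6. The isopropenyl group is made from an epimerisable acetyl group because a concerted ene closure of a prenyl chain onto C9 would place it on the C10 side of the cyclopentane, which is the C4 epimer of the target.

Key step: step 10

Assumption: the enantiomer of the oxazaborolidinium catalyst that furnishes adduct 5 with the configuration drawn is the one used.

**Route**

Step 1
Reactants: 1 1,4-benzoquinone; 2 pent-4-enoic acid
Product: 3 2-(but-3-en-1-yl)cyclohexa-2,5-diene-1,4-dione
Conditions: AgNO3 (0.2 equiv), (NH4)2S2O8 (1.3 equiv), MeCN/H2O 1:1, 65 °C, 1 in excess (2 equiv)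
Reagents that add atoms: none
Why: Minisci-type silver/persulfate decarboxylative radical alkylation of a quinone, in which the but-3-enyl radical adds to the quinone and the adduct is re-oxidised; no stereocentre is formed.

Step 2
Reactants: 3 2-(but-3-en-1-yl)cyclohexa-2,5-diene-1,4-dione; 4 cyclopenta-1,3-diene (freshly cracked from its commercial dimer)
Product: 5 endo-6-(but-3-en-1-yl)-1,4,4a,8a-tetrahydro-1,4-methanonaphthalene-5,8-dione (enantiomer drawn in the list)
Conditions: 3,3-diphenyl-1-(2-methylphenyl)tetrahydro-1H,3H-pyrrolo[1,2-c][1,3,2]oxazaborole activated with HNTf2 (oxazaborolidinium triflimide, 20 mol%, enantiomer giving 5 as drawn), CH2Cl2, −78 °C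
Reagents that add atoms: none
Why: Catalytic enantioselective quinone Diels–Alder reaction in which the diene adds endo to the unsubstituted C9=C10 bond, the catalyst-controlled face setting the four new centres, of which C9/C10 relay chirality to C6 in step 3.

Step 3
Reactants: 5 endo-6-(but-3-en-1-yl)-1,4,4a,8a-tetrahydro-1,4-methanonaphthalene-5,8-dione; 6 2-(trimethylsilyloxy)buta-1,3-diene
Product: 7 endo,anti bis-adduct 10a-(but-3-en-1-yl)-7-(trimethylsilyloxy)-1,4,4a,5,8,8a,9a,10a-octahydro-1,4-methanoanthracene-9,10-dione
Conditions: toluene, 110 °C, sealed tube, trace 2,6-di-tert-butyl-4-methylphenol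
Reagents that add atoms: none
Why: Thermal Diels–Alder reaction on the only remaining dienophile, in which the diene terminus next to the silyloxy carbon bonds to unsubstituted C13 (so C15–O lies next to C14) and the diene adds to the convex face anti to the norbornene, which sets C6 from C9/C10 (C13 forms cis but is reset in step 6).

Step 4
Reactants: 7 endo,anti bis-adduct
Product: 8 cis-4a-(but-3-en-1-yl)-7-(trimethylsilyloxy)-4a,5,8,8a-tetrahydronaphthalene-1,4-dione
Conditions: Ph2O, 250 °C, 15 min, N2 stream
Reagents that add atoms: none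
Why: Retro-Diels–Alder loss of cyclopentadiene from the norbornene unit (the cyclohexene ring B needs far more forcing conditions) unmasks the C9=C10 enedione without touching C6, and the but-3-enyl chain has no ene pathway to a five-membered ring.

Step 5
Reactants: 9 2-iodo-1,4-dimethoxybenzene; 10 1,3,5-trimethoxybenzene
Product: 12 (2,5-dimethoxyphenyl)(2,4,6-trimethoxyphenyl)iodonium tosylate, via hydroxy(tosyloxy)iodoarene 11 (not isolated)
Conditions: mCPBA (1.05 equiv), TsOH·H2O (1.05 equiv), MeCN, 55 °C; then 10, rt
Reagents that add atoms: p-toluenesulfonic acid Cc1ccc(cc1)S(=O)(=O)O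
Why: One-pot oxidation of the aryl iodide to the trivalent-iodine hydroxy(tosyloxy)iodane followed by electrophilic aromatic substitution on trimethoxybenzene is the standard diaryliodonium synthesis, and the trimethoxyphenyl group is the ligand that is not transferred later.

Step 6
Reactants: 8 cis-4a-(but-3-en-1-yl)-7-(trimethylsilyloxy)-4a,5,8,8a-tetrahydronaphthalene-1,4-dione; 12 (2,5-dimethoxyphenyl)(2,4,6-trimethoxyphenyl)iodonium tosylate
Product: 14 trans-4a-(but-3-en-1-yl)-8a-(2,5-dimethoxyphenyl)-7-(trimethylsilyloxy)-4a,5,8,8a-tetrahydronaphthalene-1,4-dione, via potassium enolate 13 (not isolated)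
Conditions: KN(SiMe3)2 (1.05 equiv), THF, −78 °C (8 added to the base); then 12, DMF, −78 to 0 °C
Reagents that add atoms: none
Why: α-Arylation of a ketone enolate with a diaryliodonium salt (ligand coupling on trivalent iodine), in which C13–H is the only acidic C–H of 8 and the aryl group enters the planar enolate anti to the pseudo-axial but-3-enyl chain on neighbouring C6 (the ring atoms 1,3 to C13 are sp2 or an unsubstituted CH2), so C13 is set with the aryl group trans to the chain and no aryl carbanion is left to add to the enedione.

Step 7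
Reactants: 14 trans-4a-(but-3-en-1-yl)-8a-(2,5-dimethoxyphenyl)-7-(trimethylsilyloxy)-4a,5,8,8a-tetrahydronaphthalene-1,4-dione
Product: 15 trans-4a-(but-3-en-1-yl)-8a-(2,5-dimethoxyphenyl)-4a,8a-dihydronaphthalene-1,4,7(8H)-trione
Conditions: Pd(OAc)2 (1.05 equiv), MeCN, rt
Reagents that add atoms: none
Why: Saegusa–Ito oxidation of the regio-defined silyl enol ether gives the C15 enone with C17=C18 (C13 is quaternary, so no other enone can form) and leaves both stereocentres untouched.

Step 8
Reactants: 15 trans-4a-(but-3-en-1-yl)-8a-(2,5-dimethoxyphenyl)-4a,8a-dihydronaphthalene-1,4,7(8H)-trione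
Product: 16 trans-8a-(2,5-dimethoxyphenyl)-4a-(3-oxobutyl)-4a,8a-dihydronaphthalene-1,4,7(8H)-trione
Conditions: PdCl2 (10 mol%), CuCl (1 equiv), O2 (1 atm), DMF/H2O 7:1, rt
Reagents that add atoms: water O
Why: Tsuji–Wacker oxidation converts the terminal alkene into the methyl ketone with Markovnikov selectivity while the electron-poor ring alkenes stay inert.

Step 9
Reactants: 16 trans-8a-(2,5-dimethoxyphenyl)-4a-(3-oxobutyl)-4a,8a-dihydronaphthalene-1,4,7(8H)-trione
Product: 17 C4–C9-bridged tetraketone (ring A as bicyclo[3.2.1]octanedione with exo acetyl on C4, ring B C15 enone, aryl on C13)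
Conditions: DBU (0.3 equiv), MeCN, 0 °C to rt, until equilibrated
Reagents that add atoms: none
Why: Intramolecular Michael addition (5-exo-trig) of the ketone α-carbon C4 to C9 of the enedione, in which the chain on C6 is axial on ring A and reaches only its own face of C9 (sets C9), while the acetyl-bearing C4 epimerises under the base to the exo position, syn to the C7 bridge and away from the C10–C11 bridge (sets C4).

Step 10
Reactants: 17 C4–C9-bridged tetraketone
Product: 18 indane-bridged C15 tert-butyldimethylsilyl enol ether (C18–C19 bond closed, C15=C17)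
Conditions: TBSOTf (1.3 equiv), 2,6-di-tert-butyl-4-methylpyridine (1.5 equiv), CH2Cl2, −78 to −20 °C
Reagents that add atoms: tert-butyldimethylsilyl trifluoromethanesulfonate CC(C)(C)[Si](C)(C)OS(=O)(=O)C(F)(F)F
Why: O-Silylation of the C15 enone carbonyl gives a 1-silyloxyallyl cation, arene carbon C19 (ortho to the C20 methoxy group) attacks its terminus C18, and loss of the arenium proton to the hindered pyridine leaves the C15=C17 silyl enol ether. The closest known reaction type is the intramolecular conjugate Friedel–Crafts alkylation of electron-rich arenes by enones, run here under silyl triflate (Mukaiyama–Michael-type) activation. The ring closed is the five-membered ring C6–C13–C26–C19–C18, formed in a 5-exo-trig mode with C17 outside the new ring. The new stereocentre C18 is fixed by the tether, since the aryl group is axial on ring B at C13 and can reach only the syn face of C18. The step needs site selectivity for C18, which is secured because the ring A enedione (whose C10 would be equally within reach) was consumed in step 9 and the enone is the most basic carbonyl, and it needs the enol double bond toward C17, which conjugate addition delivers by mechanism.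

Step 11
Reactants: 18 indane-bridged C15 tert-butyldimethylsilyl enol ether
Product: 19 C4-isopropenyl C15 tert-butyldimethylsilyl enol ether
Conditions: Ph3PCH3Br (1.5 equiv), KOtBu (1.4 equiv), THF, 0 °C to rt
Reagents that add atoms: methyltriphenylphosphonium bromide C[P+](c1ccccc1)(c1ccccc1)c1ccccc1.[Br-]
Why: Wittig methylenation is selective for the unhindered methyl ketone (C7 and C11 are flanked by quaternary C6 and C13, the silyl enol ether is inert) and gives the isopropenyl group with C4 kept in its thermodynamic exo configuration.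

Step 12
Reactants: 19 C4-isopropenyl C15 tert-butyldimethylsilyl enol ether
Product: 20 C15 enol triflate (C15=C17)
Conditions: CsF (2 equiv), PhNTf2 (1.3 equiv), DME, rt
Reagents that add atoms: N-phenylbis(trifluoromethanesulfonimide) O=S(=O)(N(c1ccccc1)S(=O)(=O)C(F)(F)F)C(F)(F)F
Why: Fluoride cleaves the silyl enol ether to the regio-defined enolate, which is triflated in situ (silyl enol ether to enol triflate exchange) without equilibration toward C14.

Step 13
Reactants: 20 C15 enol triflate
Product: 21 O,O′-dimethyl ether of the target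
Conditions: SnMe4 (2 equiv), Pd(PPh3)4 (5 mol%), LiCl (3 equiv), DMF, 80 °C
Reagents that add atoms: tetramethylstannane C[Sn](C)(C)C
Why: Stille coupling of the alkenyl triflate transfers a methyl group to C15 and tolerates the two hindered ketones and both alkenes.

Step 14
Reactants: 21 O,O′-dimethyl ether of the target
Product: 23 target hydroquinone CNP0287617.1, via quinone 22 (not isolated)
Conditions: (NH4)2Ce(NO3)6 (2.5 equiv), MeCN/H2O 2:1, 0 °C; then Na2S2O4, H2O/EtOAc, rt
Reagents that add atoms: water O
Why: Oxidative demethylation of the 1,4-dimethoxyarene by tetravalent cerium gives the quinone, which dithionite reduces to the hydroquinone, and no stereocentre or alkene is exposed to acid.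

**Compound list**

1 | 1,4-benzoquinone | O=C1C=CC(=O)C=C1 | starting material
2 | pent-4-enoic acid | C=CCCC(=O)O | starting material
3 | 2-(but-3-en-1-yl)cyclohexa-2,5-diene-1,4-dione | C=CCCC1=CC(=O)C=CC1=O | intermediate
4 | cyclopenta-1,3-diene | C1=CCC=C1 | starting material
5 | endo-6-(but-3-en-1-yl)-1,4,4a,8a-tetrahydro-1,4-methanonaphthalene-5,8-dione, single enantiomer as drawn | C=CCCC1=CC(=O)[C@@H]2[C@@H]3C=C[C@@H](C3)[C@@H]2C1=O | intermediate
6 | 2-(trimethylsilyloxy)buta-1,3-diene | C=CC(=C)O[Si](C)(C)C | starting material
7 | endo,anti bis-adduct 10a-(but-3-en-1-yl)-7-(trimethylsilyloxy)-1,4,4a,5,8,8a,9a,10a-octahydro-1,4-methanoanthracene-9,10-dione (ring B on the face of ring A anti to the norbornene; butenyl on C6 cis to H on C13) | C=CCC[C@@]12C(=O)[C@H]3[C@H]4C=C[C@H](C4)[C@H]3C(=O)[C@@H]1CC(O[Si](C)(C)C)=CC2 | intermediate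
8 | cis-4a-(but-3-en-1-yl)-7-(trimethylsilyloxy)-4a,5,8,8a-tetrahydronaphthalene-1,4-dione | C=CCC[C@@]12C(=O)C=CC(=O)[C@@H]1CC(O[Si](C)(C)C)=CC2 | intermediate
9 | 2-iodo-1,4-dimethoxybenzene | COc1ccc(OC)c(I)c1 | starting material
10 | 1,3,5-trimethoxybenzene | COc1cc(OC)cc(OC)c1 | starting material
11 | 2-[hydroxy(tosyloxy)-λ3-iodanyl]-1,4-dimethoxybenzene | COc1ccc(OC)c(I(O)OS(=O)(=O)c2ccc(C)cc2)c1 | intermediate
12 | (2,5-dimethoxyphenyl)(2,4,6-trimethoxyphenyl)iodonium p-toluenesulfonate | COc1ccc(OC)c([I+]c2c(OC)cc(OC)cc2OC)c1.Cc1ccc(cc1)S(=O)(=O)[O-] | intermediate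
13 | potassium C11 enolate of 8 (C11–O⁻, C11=C13) | C=CCC[C@@]12C(=O)C=CC([O-])=C1CC(O[Si](C)(C)C)=CC2.[K+] | intermediate
14 | trans-4a-(but-3-en-1-yl)-8a-(2,5-dimethoxyphenyl)-7-(trimethylsilyloxy)-4a,5,8,8a-tetrahydronaphthalene-1,4-dione (aryl on C13 anti to the chain on C6) | C=CCC[C@@]12C(=O)C=CC(=O)[C@]1(CC(O[Si](C)(C)C)=CC2)c1cc(OC)ccc1OC | intermediate
15 | trans-4a-(but-3-en-1-yl)-8a-(2,5-dimethoxyphenyl)-4a,8a-dihydronaphthalene-1,4,7(8H)-trione | C=CCC[C@@]12C(=O)C=CC(=O)[C@]1(CC(=O)C=C2)c1cc(OC)ccc1OC | intermediate
16 | trans-8a-(2,5-dimethoxyphenyl)-4a-(3-oxobutyl)-4a,8a-dihydronaphthalene-1,4,7(8H)-trione | CC(=O)CC[C@@]12C(=O)C=CC(=O)[C@]1(CC(=O)C=C2)c1cc(OC)ccc1OC | intermediate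
17 | key-step precursor: as 16 with the C4–C9 bond closed (ring A is a bicyclo[3.2.1]octanedione, bridge C5–C4), acetyl on C4 exo (syn to the C7 carbonyl bridge), ring B C15 enone (C17=C18), 2,5-dimethoxyphenyl on C13 anti to C5 | CC(=O)[C@H]1C[C@@]23C(=O)[C@@H]1CC(=O)[C@]2(CC(=O)C=C3)c1cc(OC)ccc1OC | intermediate
18 | key-step product: as 17 with the C18–C19 bond closed (indane ring C6/C13/C26/C19/C18) and C15 as tert-butyldimethylsilyl enol ether (C15=C17) | CC(=O)[C@H]1C[C@@]23C(=O)[C@@H]1CC(=O)[C@@]21CC(O[Si](C)(C)C(C)(C)C)=C[C@@H]3c2c(OC)ccc(OC)c21 | intermediate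
19 | as 18 with isopropenyl in place of acetyl on C4 | C=C(C)[C@H]1C[C@@]23C(=O)[C@@H]1CC(=O)[C@@]21CC(O[Si](C)(C)C(C)(C)C)=C[C@@H]3c2c(OC)ccc(OC)c21 | intermediate
20 | C15 enol trifluoromethanesulfonate (C15=C17) of the dimethyl-protected skeleton | C=C(C)[C@H]1C[C@@]23C(=O)[C@@H]1CC(=O)[C@@]21CC(OS(=O)(=O)C(F)(F)F)=C[C@@H]3c2c(OC)ccc(OC)c21 | intermediate
21 | O,O′-dimethyl ether of the target | C=C(C)[C@H]1C[C@@]23C(=O)[C@@H]1CC(=O)[C@@]21CC(C)=C[C@@H]3c2c(OC)ccc(OC)c21 | intermediate
22 | quinone of the target (C20 and C24 as carbonyls) | C=C(C)[C@H]1C[C@@]23C(=O)[C@@H]1CC(=O)[C@@]21CC(C)=C[C@@H]3C2=C1C(=O)C=CC2=O | intermediate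
23 | CNP0287617.1 | C=C(C)[C@H]1C[C@@]23C(=O)[C@@H]1CC(=O)[C@@]21CC(C)=C[C@@H]3c2c(O)ccc(O)c21 | target

Total steps: 14. Longest linear sequence: 13 (steps 1–4 and 6–14; step 5 makes the arylating salt).

**Steps most likely to fail**

Step 6. The ligand coupling at the congested enolate carbon may be slow, the wrong aryl group may be transferred or O-arylation may compete, and the facial selectivity at C13 may be incomplete. The fallback sets out from 8 and returns at 15, building the aryl ring from a quinone monoketal instead. Enolate 13 would be added at −78 °C to 4,4-dimethoxycyclohexa-2,5-dien-1-one and quenched cold with acetic acid, before the new enolate can add to the enedione, to give the Michael adduct F1. Saegusa–Ito oxidation with Pd(OAc)2 would give the ring B enone F2. Anhydrous TsOH would aromatise the ketal ring with loss of methanol to the methoxyphenol F3, whose free hydroxyl sits on C20, away from every acceptor. Me2SO4/K2CO3 would then give 15.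

Step 10. Silylation of the other ketones may outrun enone activation, the arene may add to a carbonyl carbon instead of C18, or the enol silane may be lost by protonation. The fallback sets out from 17 and returns at 21. Sc(OTf)3 (10 mol%) in MeCN would effect the same conjugate Friedel–Crafts closure to the C15 ketone F5. Double kinetic deprotonation with KN(SiMe3)2 at −78 °C in the presence of PhNTf2 would give the bis(enol triflate) F6, with enolisation on the methyl side of the acetyl group and on the C17 side of C15, away from quaternary C13. A double Stille methylation (SnMe4, Pd(PPh3)4, LiCl) would then deliver 21, the acetyl-derived triflate becoming the isopropenyl group.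

Step 9. Aldol condensation of the methyl carbon onto C7 may compete with the Michael closure, closure onto C10 may give the six-membered ring, or equilibration at C4 may be incomplete. The fallback sets out from 16 and returns at 17. TMSOTf/Et3N would convert the side-chain ketone into its internal silyl enol ether and ring B into its dienol ether, giving the bis(silyl enol ether) F4, in which only C4 is nucleophilic toward ring A. TiCl4 in CH2Cl2 at −78 °C would close C4–C9 by a Mukaiyama–Michael addition, aqueous acid work-up would restore the ring B enone, and brief DBU treatment would set C4, giving 17.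

Further compounds
F1 | step 6 | Michael adduct of enolate 13 with the quinone monoketal: C13 bears a 6,6-dimethoxy-3-oxocyclohex-4-en-1-yl group (mixture of epimers at that ring carbon), ring B still the trimethylsilyl enol ether | C=CCC[C@@]12C(=O)C=CC(=O)[C@]1(CC(O[Si](C)(C)C)=CC2)C1CC(=O)C=CC1(OC)OC
F2 | step 6 | as F1 with ring B oxidised to the C15 enone (C17=C18) | C=CCC[C@@]12C(=O)C=CC(=O)[C@]1(CC(=O)C=C2)C1CC(=O)C=CC1(OC)OC
F3 | step 6 | trans-4a-(but-3-en-1-yl)-8a-(5-hydroxy-2-methoxyphenyl)-4a,8a-dihydronaphthalene-1,4,7(8H)-trione | C=CCC[C@@]12C(=O)C=CC(=O)[C@]1(CC(=O)C=C2)c1cc(O)ccc1OC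
F4 | step 9 | bis(trimethylsilyl enol ether) of 16 (internal enol ether of the side-chain ketone, C4=C2; ring B 2-silyloxydiene, C14=C15) | CC(O[Si](C)(C)C)=CC[C@@]12C(=O)C=CC(=O)[C@]1(C=C(O[Si](C)(C)C)C=C2)c1cc(OC)ccc1OC
F5 | step 10 | C15 ketone corresponding to 18 (C18–C19 closed, C17 as CH2, acetyl on C4) | CC(=O)[C@H]1C[C@@]23C(=O)[C@@H]1CC(=O)[C@@]21CC(=O)C[C@@H]3c2c(OC)ccc(OC)c21
F6 | step 10 | bis(enol triflate) of F5 (1-(triflyloxy)vinyl group on C4 and C15 triflate with C15=C17) | C=C(OS(=O)(=O)C(F)(F)F)[C@H]1C[C@@]23C(=O)[C@@H]1CC(=O)[C@@]21CC(OS(=O)(=O)C(F)(F)F)=C[C@@H]3c2c(OC)ccc(OC)c21
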